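**Plan**

1. Retrosynthetic cuts: first the two ester C–O bonds (C9 methacrylate, C6 angelate) and the exocyclic C=C/CHO units; then the carbocycle (ring A) at C8–C9 and C5–C10. This leaves a 4-alkenyl-2(5H)-furanone (C5–C8 plus lactone carbons C11, C12) and the enol of 2-methylmalondialdehyde (C9, C10, C14, C1).
2. Enabling feature: the γ-lactone (ring B) O–C12(=O)–C11–C7–C8. As its 2-silyloxyfuran, the O-bearing C8 becomes the nucleophilic end of an exocyclic diene C8=C7–C6=C5, and the vicinal C8–O/C9–O pattern lets a temporary O–Si–O bridge tie the enol oxygen on C9 to the furan oxygen on C12.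
3. Forward order: side chain and butenolide (Takai–Utimoto olefination, Suzuki coupling) → silicon tether → tethered [4+2] closes ring A onto ring B → C6 oxygen, C8 and C7 adjusted on the butenolide → vinyl, α-methylene lactone, angelate, acrolein unit, methacrylate.
4. Stereochemistry: C9/C10 from the (E)-enol ether; C5 relative to C9/C10 from the tether-enforced endo position of C9–O together with the (E)-alkenyl group; absolute sense from the (R)-glyceraldehyde-derived dioxolane carbon C4 (erased later); C6 by oxygen delivery from C9–OH; C8 by thermodynamic epimerisation of the butenolide γ-carbon; C7 by C6–OH-directed hydrogenation.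

Key step: step 5

Remarks on the chemistry:
- Numbering (elemane): ring A = C5–C10; C4(=C3)–C15 on C5; ring B = O–C8, C7–C11(=C13)–C12(=O); C1=C2 and C14 on C10. α = face of C10–CH3, β = face of the C10 vinyl (or formyl) group.
- Assumption: in step 5 the dienophile adds to the diene face anti to the allylic C–O bond of the dioxolane (rotamer with C4–H eclipsing C5=C6). On that basis (R)-aldehyde 1 leads to the drawn enantiomer; if the opposite sense were found, the (S)-aldehyde would be used with no other change.

**Step 1**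
Reactants: 1 (R)-2,2-dimethyl-1,3-dioxolane-4-carbaldehyde; 2 2-(dichloromethyl)-4,4,5,5-tetramethyl-1,3,2-dioxaborolane
Product: 3 (E)-alkenylboronate (pinacol ester; (4S)-dioxolane)
Conditions: CrCl2, LiI, THF, 25 °C
Reagents that add atoms: none
Why: Takai–Utimoto boron olefination: the gem-dichromium species from 2 adds to the aldehyde and eliminates to the (E)-alkenylboronate under non-basic conditions, so the dioxolane stereocenter is untouched.

**Step 2**
Reactants: 3 (E)-alkenylboronate; 4 4-bromofuran-2(5H)-one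
Product: 5 4-[(E)-2-((4S)-2,2-dimethyl-1,3-dioxolan-4-yl)ethenyl]furan-2(5H)-one
Conditions: PdCl2(dppf) (5 mol%), K3PO4, THF/H2O, 50 °C
Reagents that add atoms: none
Why: Suzuki–Miyaura coupling of the vinylogous acyl bromide with the alkenylboronate proceeds with retention of the (E)-geometry.

**Step 3**
Reactants: 6 (E)-3-ethoxy-2-methylprop-2-enal
Product: 7 2-methylmalondialdehyde (enol form; (E)-3-hydroxy-2-methylprop-2-enal)
Conditions: aq. NaOH, 25 °C; then aq. HCl to pH 3
Reagents that add atoms: sodium hydroxide, [Na+].[OH-]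
Why: Addition–elimination of hydroxide at C3 of the vinylogous formate ester (vinylogous ester hydrolysis) frees the stable enol.

**Step 4**
Reactants: 7 2-methylmalondialdehyde (enol); 5 alkenylbutenolide
Product: 9 tethered triene (mixed diisopropylsilyl bis-enol ether), via silyl monotriflate 8 (not isolated)
Conditions: iPr2Si(OTf)2, 2,6-lutidine, CH2Cl2, −78 °C, slow addition of 7; then 5, Et3N, −78 → 0 °C; used without chromatography
Reagents that add atoms: diisopropylsilyl bis(trifluoromethanesulfonate), CC(C)[Si](OS(=O)(=O)C(F)(F)F)(OS(=O)(=O)C(F)(F)F)C(C)C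
Why: Sequential O-silylation of two different enols by a dialkylsilyl bis(triflate) is the usual entry to unsymmetrical silyl bis-enol ethers; the acidic enol 7 reacts first, soft enolisation of the butenolide then gives the aromatic 2-silyloxyfuran, and the push–pull enol ether settles in its (E)-form (O trans to CHO).

**Step 5**
Reactants: 9 tethered triene
Product: 11 β,γ-unsaturated hydroxy lactone aldehyde (C6=C7; 8α-O; 9α-OH; 5α-dioxolanyl; 10α-CH3; 10β-CHO), via silicon-bridged cycloadduct 10 (not isolated)
Conditions: PhMe (0.005 M), BHT (cat.), 110 °C; then HF·pyridine, pyridine, THF, −20 °C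
Reagents that add atoms: none
Why: Proposed new method: heating 9 brings the enal C9=C10, held by the O–Si–O bridge beneath the furan ring, onto the exocyclic diene C8=C7–C6=C5 of the 2-silyloxyfuran, and a concerted but asynchronous [4+2] cycloaddition (C8–C9 leading as in a vinylogous Mukaiyama–Michael addition, C5–C10 following as a 1,6-closure) forms both bonds, after which HF·pyridine cleaves both Si–O bonds and protonates the ketene acetal kinetically at C11. The closest known reaction types are the silicon-tethered intramolecular Diels–Alder reaction, the extra-annular Diels–Alder reaction of 3-vinylfurans and the Michael reactivity of 2-silyloxyfurans at C5, whereas a diene–dienophile tether through a silyl ketene acetal oxygen has no direct precedent. Ring A closes as a six-membered carbocycle by suprafacial/suprafacial [4+2] addition, and the temporary seven-membered 1,3-dioxa-2-sila ring is necessarily cis-fused across C8–C9. C9 and C10 follow from the (E)-enol ether (C9–O cis to C10–CH3); the three-atom bridge reaches only when C9–O lies endo under the furan, which puts C10–CH3 endo and CHO exo, so that C5 (side chain outside on the (E)-alkene) and C8 (ring oxygen outside) come out cis to C9–O and C10–CH3, and the absolute sense is set by attack anti to the allylic C–O bond of the dioxolane. The step needs periselectivity for the exocyclic diene over the furan 2,5-positions, which is secured because furan-type oxanorbornene adducts revert while the exocyclic adduct does not, and it needs the (E)-enol ether geometry to persist, which it should in the absence of acid. C8 is formed on purpose with its C–O bond α and is corrected in step 8.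

**Step 6**
Reactants: 11 β,γ-unsaturated hydroxy lactone aldehyde
Product: 12 6α,7α-epoxide
Conditions: VO(acac)2 (5 mol%), t-BuOOH (decane), CH2Cl2, 0 → 25 °C
Reagents that add atoms: tert-butyl hydroperoxide, CC(C)(C)OO
Why: Hydroxyl-directed epoxidation of a cyclohex-3-en-1-ol: the homoallylic C9–OH delivers oxygen to its own α face of C6=C7, fixing C6–O α (cis to the C5 side chain) despite the crowding of that face.

**Step 7**
Reactants: 12 6α,7α-epoxide
Product: 13 9-O-TBS epoxy lactone
Conditions: TBSOTf, 2,6-lutidine, CH2Cl2, −78 °C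
Reagents that add atoms: tert-butyldimethylsilyl trifluoromethanesulfonate, CC(C)(C)[Si](C)(C)OS(=O)(=O)C(F)(F)F
Why: Low-temperature silylation of the hindered secondary alcohol with a silyl triflate protects C9–OH and removes the retro-aldol pathway of the β-hydroxy aldehyde before base is used.

**Step 8**
Reactants: 13 9-O-TBS epoxy lactone
Product: 15 6α-hydroxybutenolide (8β-O epimer), via 8α-O hydroxybutenolide 14 (not isolated)
Conditions: DBU, CH2Cl2, 25 °C
Reagents that add atoms: none
Why: DBU removes H-11 and opens the β,γ-epoxy lactone (E1cB-type epoxide-to-allylic-alcohol isomerisation) with retention at C6, then equilibrates C8 through the aromatic 2-furanolate (vinylogous enolate); the planar butenolide keeps its ring oxygen equatorial on C8, which in 14 forces C9–OTBS, the C5 side chain and CHO axial, whereas in 15 these are equatorial and only C10–CH3 and C6–OH are axial, so 15 should be favoured.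

**Step 9**
Reactants: 15 6α-hydroxybutenolide (8β-O epimer)
Product: 16 saturated cis-fused lactone (H-7α; H-8α)
Conditions: H2 (1 atm), [Ir(cod)(PCy3)(py)]PF6 (10 mol%), CH2Cl2, 25 °C
Reagents that add atoms: none
Why: Hydroxyl-directed hydrogenation: the allylic C6–OH (α) binds the cationic iridium catalyst and H2 is delivered to the α face of C7=C11, giving H-7 α and hence the cis-fused lactone; aldehyde and silyl ether are inert.

**Step 10**
Reactants: 16 saturated cis-fused lactone
Product: 17 10β-vinyl lactone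
Conditions: Zn, CH2Br2, TiCl4, THF/CH2Cl2, 0 → 25 °C
Reagents that add atoms: dibromomethane, BrCBr
Why: Takai–Lombardo methylenation converts the hindered, non-enolisable aldehyde into the vinyl group under non-basic conditions that spare the lactone and the free C6–OH.

**Step 11**
Reactants: 17 10β-vinyl lactone
Product: 20 α-methylene lactone, via Mannich base 18 (not isolated), via methiodide 19 (not isolated)
Conditions: LiN(iPr)2 (2.5 equiv), THF, −78 °C; CH2=NMe2+ I−, −78 → 0 °C; then MeI, MeOH, 25 °C; then aq. NaHCO3, CH2Cl2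
Reagents that add atoms: N,N-dimethylmethyleneiminium iodide, C=[N+](C)C.[I-]
Why: Mannich-type α-methylenation of the γ-lactone: the lithium enolate (the C6 alkoxide takes one equivalent of base and, being trans-diaxial to C11, cannot relactonise) is aminomethylated, and quaternisation followed by E1cB elimination installs C11=C13 without touching any stereocenter.

**Step 12**
Reactants: 20 α-methylene lactone; 21 angelic acid
Product: 22 6α-angelate
Conditions: 21, 2,4,6-trichlorobenzoyl chloride, Et3N, PhMe, 25 °C; then 20, 80 °C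
Reagents that add atoms: none
Why: Yamaguchi esterification through the preformed mixed anhydride, without nucleophilic catalyst, acylates the axial C6–OH and is the usual way to avoid isomerisation of the (Z)-enoate to the tiglate.

**Step 13**
Reactants: 22 6α-angelate
Product: 23 4,15-diol
Conditions: AcOH/H2O (4:1), 40 °C
Reagents that add atoms: none
Why: Mild acid hydrolysis of the terminal acetonide; the neopentylic TBS ether, both unsaturated esters and the α-methylene lactone tolerate aqueous acetic acid.

**Step 14**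
Reactants: 23 4,15-diol
Product: 24 15-O-TBS ether (C4–OH free)
Conditions: TBSCl, imidazole, CH2Cl2, 0 °C
Reagents that add atoms: tert-butyldimethylsilyl chloride, CC(C)(C)[Si](C)(C)Cl
Why: Selective silylation of the primary hydroxyl of the 1,2-diol leaves the secondary C4–OH free.

**Step 15**
Reactants: 24 15-O-TBS ether
Product: 25 C4 ketone
Conditions: Dess–Martin periodinane, NaHCO3, CH2Cl2, 0 → 25 °C
Reagents that add atoms: none
Why: Buffered Dess–Martin oxidation gives the α-silyloxy ketone without epimerising C5 or eliminating the β-angelate; the auxiliary stereocenter at C4 is erased here.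

**Step 16**
Reactants: 25 C4 ketone
Product: 26 C4=C3 methylene compound
Conditions: Zn, CH2Br2, TiCl4, THF/CH2Cl2, 0 → 25 °C
Reagents that add atoms: dibromomethane, BrCBr
Why: Takai–Lombardo methylenation is selective for ketones over esters and lactones and is non-basic, so the β-acyloxy ketone becomes the 1,1-disubstituted alkene without elimination.

**Step 17**
Reactants: 26 C4=C3 methylene compound
Product: 27 9α,15-diol
Conditions: HF·pyridine, pyridine, THF, 0 → 25 °C
Reagents that add atoms: none
Why: HF·pyridine cleaves both TBS ethers (primary allylic at C15, secondary at C9) while the esters and the lactone are stable to these mildly acidic conditions.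

**Step 18**
Reactants: 27 9α,15-diol
Product: 28 15-al (9α-OH)
Conditions: MnO2, CH2Cl2, 25 °C
Reagents that add atoms: none
Why: MnO2 oxidises only the allylic primary alcohol, giving the 2-substituted acrolein and leaving the secondary C9–OH untouched.

**Step 19**
Reactants: 28 15-al (9α-OH); 29 methacryloyl chloride
Product: 30 CNP0102441.1
Conditions: Et3N, DMAP (cat.), CH2Cl2, 0 °C
Reagents that add atoms: none
Why: DMAP-catalysed acylation of the remaining secondary alcohol completes the target; all six ring stereocenters are already in place.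

**Compound list**

1 | (R)-2,2-dimethyl-1,3-dioxolane-4-carbaldehyde | O=C[C@H]1COC(C)(C)O1 | starting material
2 | 2-(dichloromethyl)-4,4,5,5-tetramethyl-1,3,2-dioxaborolane | ClC(Cl)B1OC(C)(C)C(C)(C)O1 | starting material
3 | 2-[(E)-2-((4S)-2,2-dimethyl-1,3-dioxolan-4-yl)ethenyl]-4,4,5,5-tetramethyl-1,3,2-dioxaborolane | CC1(C)OB(/C=C/[C@H]2COC(C)(C)O2)OC1(C)C | intermediate
4 | 4-bromofuran-2(5H)-one | O=C1C=C(Br)CO1 | starting material
5 | 4-[(E)-2-((4S)-2,2-dimethyl-1,3-dioxolan-4-yl)ethenyl]furan-2(5H)-one | O=C1C=C(/C=C/[C@H]2COC(C)(C)O2)CO1 | intermediate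
6 | (E)-3-ethoxy-2-methylprop-2-enal | CCO/C=C(\C)C=O | starting material
7 | 2-methylmalondialdehyde, enol form, (E)-3-hydroxy-2-methylprop-2-enal | O/C=C(\C)C=O | intermediate
8 | (E)-3-[diisopropyl(trifluoromethanesulfonyloxy)silyloxy]-2-methylprop-2-enal | CC(C)[Si](O/C=C(\C)C=O)(C(C)C)OS(=O)(=O)C(F)(F)F | intermediate (not isolated)
9 | mixed silyl bis-enol ether: iPr2Si joins the 2-oxygen of 4-[(E)-2-((4S)-dioxolanyl)ethenyl]furan to the enol oxygen of (E)-2-methyl-3-oxoprop-1-enyl | CC(C)[Si](O/C=C(\C)C=O)(C(C)C)Oc1cc(/C=C/[C@H]2COC(C)(C)O2)co1 | intermediate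
10 | cycloadduct: ring A with C6=C7, 10β-CHO, 10α-CH3, 5α-dioxolanyl, 8α-O, 9α-O; ketene acetal C11=C12 in ring B; iPr2Si bridging the oxygens on C12 and C9 | O=C[C@@]1(C)[C@H]([C@H]3COC(C)(C)O3)C=C2C=C4O[Si](C(C)C)(C(C)C)O[C@H]1[C@H]2O4 | intermediate (not isolated)
11 | 8,12-olide with C6=C7, 8α-O (H-8β), 9α-OH, 10α-CH3, 10β-CHO, 5α-[(4S)-dioxolanyl] | O=C[C@@]1(C)[C@H]([C@H]3COC(C)(C)O3)C=C2CC(=O)O[C@@H]2[C@@H]1O | intermediate
12 | 6α,7α-epoxide of 11 | O=C[C@@]1(C)[C@H]([C@H]3COC(C)(C)O3)[C@@H]4O[C@@]42CC(=O)O[C@@H]2[C@@H]1O | intermediate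
13 | 9-O-TBS ether of 12 | O=C[C@@]1(C)[C@H]([C@H]3COC(C)(C)O3)[C@@H]4O[C@@]42CC(=O)O[C@@H]2[C@@H]1O[Si](C)(C)C(C)(C)C | intermediate
14 | 6α-hydroxy butenolide (C7=C11), 8α-O (kinetic C8 epimer), 9α-OTBS | O=C[C@@]1(C)[C@H]([C@H]3COC(C)(C)O3)[C@H](O)C2=CC(=O)O[C@@H]2[C@@H]1O[Si](C)(C)C(C)(C)C | intermediate (not isolated)
15 | 6α-hydroxy butenolide (C7=C11), 8β-O (H-8α), 9α-OTBS | O=C[C@@]1(C)[C@H]([C@H]3COC(C)(C)O3)[C@H](O)C2=CC(=O)O[C@H]2[C@@H]1O[Si](C)(C)C(C)(C)C | intermediate
16 | cis-fused saturated lactone (H-7α, H-8α), 6α-OH, 9α-OTBS, 10β-CHO | O=C[C@@]1(C)[C@H]([C@H]3COC(C)(C)O3)[C@H](O)[C@H]2CC(=O)O[C@H]2[C@@H]1O[Si](C)(C)C(C)(C)C | intermediate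
17 | 10β-vinyl analogue of 16 | C=C[C@@]1(C)[C@H]([C@H]3COC(C)(C)O3)[C@H](O)[C@H]2CC(=O)O[C@H]2[C@@H]1O[Si](C)(C)C(C)(C)C | intermediate
18 | 11-(dimethylaminomethyl) lactone (C11 epimers) | C=C[C@@]1(C)[C@H]([C@H]3COC(C)(C)O3)[C@H](O)[C@H]2C(CN(C)C)C(=O)O[C@H]2[C@@H]1O[Si](C)(C)C(C)(C)C | intermediate (not isolated)
19 | trimethylammonium iodide of 18 | C=C[C@@]1(C)[C@H]([C@H]3COC(C)(C)O3)[C@H](O)[C@H]2C(C[N+](C)(C)C)C(=O)O[C@H]2[C@@H]1O[Si](C)(C)C(C)(C)C.[I-] | intermediate (not isolated)
20 | α-methylene lactone (C11=C13), 6α-OH, 9α-OTBS, acetonide | C=C[C@@]1(C)[C@H]([C@H]3COC(C)(C)O3)[C@H](O)[C@H]2C(=C)C(=O)O[C@H]2[C@@H]1O[Si](C)(C)C(C)(C)C | intermediate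
21 | angelic acid, (Z)-2-methylbut-2-enoic acid | C/C=C(/C)C(=O)O | starting material
22 | 6α-angelate of 20 | C=C[C@@]1(C)[C@H]([C@H]3COC(C)(C)O3)[C@H](OC(=O)/C(C)=C\C)[C@H]2C(=C)C(=O)O[C@H]2[C@@H]1O[Si](C)(C)C(C)(C)C | intermediate
23 | 4,15-diol (4S) | C=C[C@@]1(C)[C@H]([C@H](O)CO)[C@H](OC(=O)/C(C)=C\C)[C@H]2C(=C)C(=O)O[C@H]2[C@@H]1O[Si](C)(C)C(C)(C)C | intermediate
24 | 15-O-TBS ether, C4–OH free | C=C[C@@]1(C)[C@H]([C@H](O)CO[Si](C)(C)C(C)(C)C)[C@H](OC(=O)/C(C)=C\C)[C@H]2C(=C)C(=O)O[C@H]2[C@@H]1O[Si](C)(C)C(C)(C)C | intermediate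
25 | C4 ketone (5α side chain C(=O)CH2OTBS) | C=C[C@@]1(C)[C@H](C(=O)CO[Si](C)(C)C(C)(C)C)[C@H](OC(=O)/C(C)=C\C)[C@H]2C(=C)C(=O)O[C@H]2[C@@H]1O[Si](C)(C)C(C)(C)C | intermediate
26 | C4=C3 methylene compound (side chain C(=CH2)CH2OTBS) | C=C[C@@]1(C)[C@H](C(=C)CO[Si](C)(C)C(C)(C)C)[C@H](OC(=O)/C(C)=C\C)[C@H]2C(=C)C(=O)O[C@H]2[C@@H]1O[Si](C)(C)C(C)(C)C | intermediate
27 | 9α,15-diol | C=C[C@@]1(C)[C@H](C(=C)CO)[C@H](OC(=O)/C(C)=C\C)[C@H]2C(=C)C(=O)O[C@H]2[C@@H]1O | intermediate
28 | 15-al, 9α-OH | C=C[C@@]1(C)[C@H](C(=C)C=O)[C@H](OC(=O)/C(C)=C\C)[C@H]2C(=C)C(=O)O[C@H]2[C@@H]1O | intermediate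
29 | methacryloyl chloride | CC(=C)C(=O)Cl | starting material
30 | CNP0102441.1 | C=C[C@@]1(C)[C@H](C(=C)C=O)[C@H](OC(=O)/C(C)=C\C)[C@H]2C(=C)C(=O)O[C@H]2[C@@H]1OC(=O)C(=C)C | target

**Step count and risks**

Total: 19 steps. Longest linear sequence: 18 steps (steps 1, 2 and 4–19, from aldehyde 1); step 3 is a one-step side branch.

Steps most likely to fail:

Step 5 (tethered cycloaddition). What may go wrong: hydrolysis or thermal breakdown of the mixed silyl bis-enol ether before cycloaddition; cycloaddition across the furan 2,5-positions; loss of the C9 silyloxy group by addition–elimination in place of ring closure; or weak facial bias from the dioxolane. The fallback uses known chemistry without the tether, sets out from 5 and 7 and returns at 11. Compound 5 is O-silylated (TIPSOTf, Et3N) to the 2-(triisopropylsilyloxy)-4-alkenylfuran F1, and 7 is silylated (Et3SiCl, Et3N) to (E)-3-(triethylsilyloxy)-2-methylprop-2-enal F2. The two are joined in an intermolecular extra-annular Diels–Alder reaction of the 3-vinylfuran type under high pressure (CH2Cl2, 13 kbar, 25 °C) to the bis-silylated cycloadduct F3 (the isomer with CHO exo; the CHO-endo isomer is expected beside it). HF·pyridine then gives 11, which is separated by chromatography from the diastereomer that stems from the endo adduct.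

Step 6 (directed epoxidation). What may go wrong: slow oxygen delivery to the crowded α face, so that undirected attack on the β face competes, or oxidation of the aldehyde. The fallback puts the oxygen on the open β face and inverts C6 by oxidation and reduction; it sets out from 11 and returns at 15. Silylation (TBSOTf, 2,6-lutidine) gives the 9-O-TBS β,γ-unsaturated lactone F4, and mCPBA/NaHCO3 gives the 6β,7β-epoxide F5. DBU opens it and equilibrates C8 as in step 8, giving the 6β-hydroxybutenolide F6, and Dess–Martin periodinane gives the 6-oxo butenolide F7. Luche reduction (NaBH4, CeCl3·7H2O, aqueous EtOH, −15 °C, conditions under which the aldehyde is masked as its hydrate) should deliver hydride from the β face, the α face being blocked by the axial C10–CH3, to give 15.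

Step 12 (angelate). What may go wrong: isomerisation of the (Z)-enoate to the (E)-enoate during activation, or failure to acylate the hindered axial alcohol. The fallback builds the (Z)-double bond on the ester; it sets out from 20 and returns at 22. Compound 20 is acylated with 2-(diphenoxyphosphoryl)propanoic acid (DCC, DMAP) to the phosphonopropionate ester F8. A Z-selective Horner–Wadsworth–Emmons reaction with acetaldehyde (NaH, THF, −78 °C) then gives 22.

**Further compounds**

F1 | step 5 | triisopropyl[[4-[(E)-2-((4S)-2,2-dimethyl-1,3-dioxolan-4-yl)ethenyl]furan-2-yl]oxy]silane | CC(C)[Si](Oc1cc(/C=C/[C@H]2COC(C)(C)O2)co1)(C(C)C)C(C)C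
F2 | step 5 | (E)-3-(triethylsilyloxy)-2-methylprop-2-enal | CC[Si](CC)(CC)O/C=C(\C)C=O
F3 | step 5 | untethered cycloadduct (C6=C7; C12–OTIPS ketene acetal; 8α-O; 9α-OTES; 5α-dioxolanyl; 10α-CH3; 10β-CHO) | O=C[C@@]1(C)[C@H]([C@H]3COC(C)(C)O3)C=C2C=C(O[Si](C(C)C)(C(C)C)C(C)C)O[C@@H]2[C@@H]1O[Si](CC)(CC)CC
F4 | step 6 | 9-O-TBS ether of 11 | O=C[C@@]1(C)[C@H]([C@H]3COC(C)(C)O3)C=C2CC(=O)O[C@@H]2[C@@H]1O[Si](C)(C)C(C)(C)C
F5 | step 6 | 6β,7β-epoxide of F4 | O=C[C@@]1(C)[C@H]([C@H]3COC(C)(C)O3)[C@H]4O[C@]42CC(=O)O[C@@H]2[C@@H]1O[Si](C)(C)C(C)(C)C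
F6 | step 6 | 6β-hydroxy butenolide (C7=C11), 8β-O, 9α-OTBS | O=C[C@@]1(C)[C@H]([C@H]3COC(C)(C)O3)[C@@H](O)C2=CC(=O)O[C@H]2[C@@H]1O[Si](C)(C)C(C)(C)C
F7 | step 6 | 6-oxo butenolide (C7=C11), 8β-O, 9α-OTBS | O=C[C@@]1(C)[C@H]([C@H]3COC(C)(C)O3)C(=O)C2=CC(=O)O[C@H]2[C@@H]1O[Si](C)(C)C(C)(C)C
F8 | step 12 | 6α-[2-(diphenoxyphosphoryl)propanoate] of 20 | C=C[C@@]1(C)[C@H]([C@H]3COC(C)(C)O3)[C@H](OC(=O)C(C)P(=O)(Oc4ccccc4)Oc4ccccc4)[C@H]2C(=C)C(=O)O[C@H]2[C@@H]1O[Si](C)(C)C(C)(C)C
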